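**Assumption:** the target has no stereocentre and no E/Z-defined alkene, so the "single enantiomer" is the one achiral compound drawn. Flavonoid numbering is used for the tetracycle (coumaronochromone = isoflavone with an O bridge from C-2 to C-2'); "prenyl" = 3-methylbut-2-en-1-yl.

## Retrosynthetic overview

1. Target 14 ⇒ 5-O-prenyl ether 13 by a formal [1,3] O→C prenyl shift. The ether masks O-5 during ring closure and is the source of the C-6 prenyl.
2. 13 ⇒ acyclic ketene dithioacetal 10 (A ring plus C-2/C-3/C-4) and hydroxy-prenyl-benzoquinone 5 (complete B ring). One operation forms the furan and then the γ-pyranone.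
3. 10 ⇒ acetophenone 9 ⇒ chromene 8 ⇒ phloroacetophenone 6 + prenal 7.
4. 5 ⇒ 3-prenyl-2,4-dihydroxybenzaldehyde 3 (Dakin, then oxidation) ⇒ 2,4-dihydroxybenzaldehyde 1 + prenyl bromide 2.
5. Ring order: dimethylpyran (step 3), then furan and γ-pyranone together (step 6); both benzene rings are bought.

## Route

Step 1
Reactants: 1 2,4-dihydroxybenzaldehyde; 2 prenyl bromide (1-bromo-3-methylbut-2-ene)
Product: 3 2,4-dihydroxy-3-prenylbenzaldehyde
Conditions: KOH (1.1 equiv), H2O, 0 °C → rt
Reagents that add atoms: none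
Why: Aqueous-base C-prenylation of an ambident resorcinol-type phenoxide, where the protic medium favours C- over O-alkylation and C-3 (between both oxygens) is the most nucleophilic carbon; modest yield is expected, with the 5-prenyl and O-prenyl isomers removed by chromatography.

Step 2
Reactants: 3 2,4-dihydroxy-3-prenylbenzaldehyde
Product: 5 2-hydroxy-3-prenyl-1,4-benzoquinone, via 3-prenylbenzene-1,2,4-triol 4 (not isolated)
Conditions: 30% H2O2 (1.05 equiv), NaOH, THF/H2O, 0 °C, N2; then HCl to pH 2, FeCl3 (2.2 equiv), 0 °C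
Reagents that add atoms: hydrogen peroxide, OO
Why: Dakin oxidation of an ortho/para-hydroxybenzaldehyde (aryl migration, formate hydrolysis) gives the hydroxyhydroquinone, which Fe(III) oxidises to the 2-hydroxy-1,4-quinone; the isolated prenyl alkene is inert to alkaline peroxide.

Step 3
Reactants: 6 1-(2,4,6-trihydroxyphenyl)ethanone (phloroacetophenone); 7 3-methylbut-2-enal (prenal)
Product: 8 1-(5,7-dihydroxy-2,2-dimethyl-2H-chromen-6-yl)ethanone
Conditions: EDDA (10 mol%), xylene, 140 °C; 6 in slight excess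
Reagents that add atoms: none
Why: Knoevenagel-type condensation at C-3 then oxa-6π electrocyclisation of the o-quinone methide (formal [3+3] chromenylation); closure through the para oxygen keeps both carbonyl-flanking OH groups, and the symmetry of 6 makes C-3 and C-5 equivalent.

Step 4
Reactants: 8 1-(5,7-dihydroxy-2,2-dimethyl-2H-chromen-6-yl)ethanone; 2 prenyl bromide
Product: 9 1-[5-hydroxy-2,2-dimethyl-7-(prenyloxy)-2H-chromen-6-yl]ethanone
Conditions: K2CO3 (1.1 equiv), acetone, rt
Reagents that add atoms: none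
Why: Williamson mono-etherification, which stops after one alkylation because the remaining OH is chelated to the acetyl group; the 7-OH (next to H-8) should react in preference to the 5-OH (peri to H-4), and the isomer is checked by NOE (OCH2 to H-8).

Step 5
Reactants: 9 1-[5-hydroxy-2,2-dimethyl-7-(prenyloxy)-2H-chromen-6-yl]ethanone
Product: 10 1-[5-hydroxy-2,2-dimethyl-7-(prenyloxy)-2H-chromen-6-yl]-3,3-bis(methylsulfanyl)prop-2-en-1-one
Conditions: NaH (3.2 equiv), CS2 (1.2 equiv), THF, 0 °C; then MeI (2.1 equiv), 0 °C → rt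
Reagents that add atoms: carbon disulfide, S=C=S; iodomethane, CI
Why: α-Oxoketene dithioacetal synthesis (enolate addition to CS2, then double S-methylation); the soft thiolates are methylated much faster than the chelated, hindered phenoxide, and low temperature keeps the product acyclic.

Step 6
Reactants: 10 ketene dithioacetal; 5 2-hydroxy-3-prenyl-1,4-benzoquinone
Product: 13 4',5'-dihydroxy-3'-prenyl-5-(prenyloxy)-6'',6''-dimethylpyrano[2'',3'':7,8]coumaronochromone, via hydroquinone Michael adduct 11 (not isolated), via 2-methylthio-3-aroylbenzofuran 12 (not isolated)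
Conditions: Zn(OTf)2 (20 mol%), 4 Å MS, CH2Cl2/MeNO2, slow addition of 5, 0 °C → 40 °C, N2 sweep
Reagents that add atoms: none
Why: Proposed new method: a Nenitzescu-type formal [3+2] benzofuran annulation run on an acyclic α-oxoketene dithioacetal – Zn(II) chelates the 2-OH/C-1=O unit of 5 so the push–pull alkene carbon of 10 adds 1,4 at C-5 (the enone of the carbonyl that is not part of the vinylogous acid) to give 11, the new hydroquinone OH at C-4 adds to the bis(methylthio)carbenium carbon and expels MeSH (furan ring, 12), and the only free A-ring OH then displaces the second MeS group by addition–elimination at the vinylogous thioester (γ-pyranone ring), the prenyl ether blocking the other ortho oxygen so that only the angular isomer can form; the closest known reaction types are the Nenitzescu 5-hydroxybenzofuran synthesis from enaminones and quinones and the cyclisation of o-hydroxyaryl ketene dithioacetals to 2-(methylthio)chromones; no stereocentre is formed.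

Step 7
Reactants: 13 5-O-prenyl coumaronochromone
Product: 14 4',5,5'-trihydroxy-3',6-diprenyl-6'',6''-dimethylpyrano[2'',3'':7,8]coumaronochromone (target CNP0329721.0)
Conditions: montmorillonite K10, CH2Cl2, 0 °C → rt, short contact time
Reagents that add atoms: none
Why: Acid-clay-mediated formal [1,3] O→C prenyl shift (tight ion pair, Friedel–Crafts-type recombination) of the carbonyl-chelated 5-O-prenyl ether; C-6 is the only open ortho position (C-4a and C-8 are substituted), and the chelated 5-OH formed is a poor nucleophile for chroman formation.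

## Compound list

1 | 2,4-dihydroxybenzaldehyde | O=Cc1ccc(O)cc1O | starting material
2 | prenyl bromide (1-bromo-3-methylbut-2-ene) | CC(C)=CCBr | starting material
3 | 2,4-dihydroxy-3-(3-methylbut-2-en-1-yl)benzaldehyde | O=Cc1ccc(O)c(CC=C(C)C)c1O | intermediate
4 | 3-(3-methylbut-2-en-1-yl)benzene-1,2,4-triol | Oc1ccc(O)c(CC=C(C)C)c1O | intermediate (not isolated)
5 | 2-hydroxy-3-(3-methylbut-2-en-1-yl)cyclohexa-2,5-diene-1,4-dione | O=C1C=CC(=O)C(CC=C(C)C)=C1O | intermediate
6 | 1-(2,4,6-trihydroxyphenyl)ethanone | CC(=O)c1c(O)cc(O)cc1O | starting material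
7 | 3-methylbut-2-enal | CC(C)=CC=O | starting material
8 | 1-(5,7-dihydroxy-2,2-dimethyl-2H-chromen-6-yl)ethanone | CC(=O)c1c(O)cc2OC(C)(C)C=Cc2c1O | intermediate
9 | 1-[5-hydroxy-2,2-dimethyl-7-(3-methylbut-2-en-1-yloxy)-2H-chromen-6-yl]ethanone | CC(=O)c1c(OCC=C(C)C)cc2OC(C)(C)C=Cc2c1O | intermediate
10 | 1-[5-hydroxy-2,2-dimethyl-7-(3-methylbut-2-en-1-yloxy)-2H-chromen-6-yl]-3,3-bis(methylsulfanyl)prop-2-en-1-one | CSC(SC)=CC(=O)c1c(OCC=C(C)C)cc2OC(C)(C)C=Cc2c1O | intermediate
11 | 10 carrying a 2,4,5-trihydroxy-3-prenylphenyl group on C-2 of the propenone (hydroquinone Michael adduct) | CSC(SC)=C(C(=O)c1c(OCC=C(C)C)cc2OC(C)(C)C=Cc2c1O)c1cc(O)c(O)c(CC=C(C)C)c1O | intermediate (not isolated)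
12 | [5,6-dihydroxy-2-(methylsulfanyl)-7-prenyl-1-benzofuran-3-yl][5-hydroxy-2,2-dimethyl-7-(prenyloxy)-2H-chromen-6-yl]methanone | CSc1oc2c(CC=C(C)C)c(O)c(O)cc2c1C(=O)c1c(OCC=C(C)C)cc2OC(C)(C)C=Cc2c1O | intermediate (not isolated)
13 | coumaronochromone with 5-O-prenyl, H at C-6, 2,2-dimethylpyran fused at O-7/C-8, 3'-prenyl and 4',5'-dihydroxy | CC(C)=CCOc1cc2OC(C)(C)C=Cc2c3oc4oc5c(CC=C(C)C)c(O)c(O)cc5c4c(=O)c13 | intermediate
14 | coumaronochromone with 5-OH, 6-prenyl, 2,2-dimethylpyran fused at O-7/C-8, 3'-prenyl and 4',5'-dihydroxy (CNP0329721.0, achiral) | CC(C)=CCc1c2c(c3oc4oc5c(CC=C(C)C)c(O)c(O)cc5c4c(=O)c3c1O)C=CC(C)(C)O2 | target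

## Step count

- Total steps: 7.
- Longest linear sequence: 5 (steps 3, 4, 5, 6, 7 from phloroacetophenone); the quinone branch is 2 steps (steps 1, 2).

## Three steps most likely to fail, with fallbacks

**Step 6 (double annulation).** The dithioacetal carbon may be too weak a nucleophile for the hydroxyquinone, the acid may ionise the prenyl ether before the pyranone closes, or the adduct 11 may be oxidised by excess 5. The fallback sets out from 10 and comes back at 13. Heating 10 with morpholine in ethanol exchanges one MeS group and lets the single free OH close the pyranone, giving 8,8-dimethyl-2-(morpholin-4-yl)-5-(prenyloxy)-4H,8H-pyrano[2,3-h]chromen-4-one F1. This true enaminone is then used in a classical Nenitzescu benzofuran annulation with 5 in acetic acid at 40 °C, which expels morpholine and gives 13. The two rings are then made in two flasks.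

**Step 7 (O→C prenyl shift).** The prenyl cation may be lost or captured by the B-ring catechol, or the 3'-prenyl/4'-OH pair may cyclise to a chroman on the clay. The fallback sets out from 8 and comes back at 14, placing the C-prenyl by a thermal sigmatropic route before the annulation. Selective protection of the less hindered OH of 8 (MOMCl, DIPEA) gives 1-[5-hydroxy-7-(methoxymethoxy)-2,2-dimethyl-2H-chromen-6-yl]ethanone F2. O-Prenylation of the remaining chelated OH (2, K2CO3, DMF, 60 °C) gives 1-[7-(methoxymethoxy)-2,2-dimethyl-5-(prenyloxy)-2H-chromen-6-yl]ethanone F3. A para-Claisen–Cope rearrangement (PhNEt2, 190 °C; both ortho positions blocked) delivers 1-[5-hydroxy-7-(methoxymethoxy)-2,2-dimethyl-8-prenyl-2H-chromen-6-yl]ethanone F4. NaH/CS2/MeI then gives the ketene dithioacetal of F4, F5. The same double annulation with 5 gives the 5-O-MOM ether of the target, F6, and 1 M HCl in MeOH at 40 °C releases 14.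

**Step 4 (site-selective O-prenylation).** The preference for the 7-OH rests on a steric and chelation argument and could be low. The fallback sets out from 6 and comes back at 13, closing the pyranone while the two ortho OH groups are still equivalent. Treating 6 with t-BuOK/CS2 and then MeI gives 5,7-dihydroxy-2-(methylsulfanyl)-4H-chromen-4-one F7. Alkylation of the acidic 7-OH with 3-chloro-3-methylbut-1-yne (K2CO3, KI, CuI, acetone) gives 5-hydroxy-7-[(2-methylbut-3-yn-2-yl)oxy]-2-(methylsulfanyl)-4H-chromen-4-one F8. A thermal propargyl Claisen/[1,5]-H/oxa-6π sequence (xylene, 140 °C) gives the angular 5-hydroxy-8,8-dimethyl-2-(methylsulfanyl)-4H,8H-pyrano[2,3-h]chromen-4-one F9. O-Prenylation of the chelated 5-OH (2, K2CO3, DMF, 60 °C) gives 8,8-dimethyl-5-(prenyloxy)-2-(methylsulfanyl)-4H,8H-pyrano[2,3-h]chromen-4-one F10. F10 and 5 with Zn(OTf)2 then form only the furan ring and give 13.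

## Further compounds

F1 | step 6 | 8,8-dimethyl-2-(morpholin-4-yl)-5-(3-methylbut-2-en-1-yloxy)-4H,8H-pyrano[2,3-h]chromen-4-one | C1COCCN1c1cc(=O)c2c(OCC=C(C)C)cc3OC(C)(C)C=Cc3c2o1
F2 | step 7 | 1-[5-hydroxy-7-(methoxymethoxy)-2,2-dimethyl-2H-chromen-6-yl]ethanone | CC(=O)c1c(OCOC)cc2OC(C)(C)C=Cc2c1O
F3 | step 7 | 1-[7-(methoxymethoxy)-2,2-dimethyl-5-(3-methylbut-2-en-1-yloxy)-2H-chromen-6-yl]ethanone | CC(=O)c1c(OCOC)cc2OC(C)(C)C=Cc2c1OCC=C(C)C
F4 | step 7 | 1-[5-hydroxy-7-(methoxymethoxy)-2,2-dimethyl-8-(3-methylbut-2-en-1-yl)-2H-chromen-6-yl]ethanone | CC(=O)c1c(OCOC)c(CC=C(C)C)c2OC(C)(C)C=Cc2c1O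
F5 | step 7 | 1-[5-hydroxy-7-(methoxymethoxy)-2,2-dimethyl-8-(3-methylbut-2-en-1-yl)-2H-chromen-6-yl]-3,3-bis(methylsulfanyl)prop-2-en-1-one | CSC(SC)=CC(=O)c1c(OCOC)c(CC=C(C)C)c2OC(C)(C)C=Cc2c1O
F6 | step 7 | 5-O-methoxymethyl ether of target 14 | CC(C)=CCc1c(OCOC)c2c(=O)c3c4cc(O)c(O)c(CC=C(C)C)c4oc3oc2c2C=CC(C)(C)Oc12
F7 | step 4 | 5,7-dihydroxy-2-(methylsulfanyl)-4H-chromen-4-one | CSc1cc(=O)c2c(O)cc(O)cc2o1
F8 | step 4 | 5-hydroxy-7-[(2-methylbut-3-yn-2-yl)oxy]-2-(methylsulfanyl)-4H-chromen-4-one | CSc1cc(=O)c2c(O)cc(OC(C)(C)C#C)cc2o1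
F9 | step 4 | 5-hydroxy-8,8-dimethyl-2-(methylsulfanyl)-4H,8H-pyrano[2,3-h]chromen-4-one | CSc1cc(=O)c2c(O)cc3OC(C)(C)C=Cc3c2o1
F10 | step 4 | 8,8-dimethyl-5-(3-methylbut-2-en-1-yloxy)-2-(methylsulfanyl)-4H,8H-pyrano[2,3-h]chromen-4-one | CSc1cc(=O)c2c(OCC=C(C)C)cc3OC(C)(C)C=Cc3c2o1
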